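Remark on the chemistry: ring B2 is brought in as 4-iodo-2-methoxyphenol, not the bromide, because an aryl iodide couples with methyl propiolate under mild conditions; the iodophenol is taken to be purchasable.

## Analysis of the target

The target is a biflavonol with no stereocentre. Unit 1 is a 3,5-dihydroxy-7-methoxyflavone (rings A1, C1, B1) and unit 2 a 3,5,7-trihydroxyflavone (rings A2, C2, B2). The two units are joined by an ether oxygen between C4' of ring B1 and C4' of ring B2. Ring B1 carries a free 3'-hydroxyl and ring B2 a 3'-methoxy group, both ortho to the bridging oxygen, so the diaryl ether is unsymmetrical and flanked on both sides. The molecule has six free hydroxyls: two 3-hydroxy-4-pyranone enols, two chelated 5-hydroxyls, one 7-hydroxyl and one 3'-hydroxyl. This polyphenol is sensitive to base and to oxidants, so all oxygens are carried as ethers and freed in the last step. The difficulty is that the two halves are almost identical yet differ at three oxygens (7-OMe against 7-OH, 3'-OH against 3'-OMe), which rules out any dimerisation and requires two pyranone rings to be built with different ring A patterns. The strategy rests on the position of C4a in each unit: it lies between C8a (bearing O1) and C5 (bearing oxygen) and para to the C7 oxygen. Each ring A is therefore a 3,5-dioxygenated phenoxy ring with two equivalent ortho carbons, and each C4–C4a bond is an arene acylation. Two further features complete the plan: C3 of each chromone is the nucleophilic carbon of the O1–C2=C3 enol ether and can be oxygenated late, and the only methyl ether of ring A1 that must be removed is the one peri to C4=O.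

## Retrosynthetic reasoning

Target 19 is traced back to the fully protected bis-flavonol 18 by cutting three benzyl O–C bonds (5-O and 7-O of unit 2, 3'-O of ring B1) and the methyl O–C bond at C5 of unit 1. The 5-methyl ether sits peri to the C4 carbonyl and can be cleaved by a chelating Lewis acid while the 7-methyl and 3'-methyl ethers stay. This allows ring A1 to come from a symmetric dimethyl ether.

Compound 18 is traced back to bis-flavone 16 by removing both C3–O bonds. C3 is the electron-rich terminus of the enol ether in each chromone, so the forward step is a twofold oxygen transfer to C2=C3 (bis-epoxide 17) followed by acid opening. Leaving the 3-oxygens out until this point means both C rings can come from plain acrylic acid arms.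

Bis-flavone 16 is cut at C4–C4a of unit 1 and of unit 2, giving the bis[(Z)-3-aryloxyacrylic acid] 14 (reacting through its bis mixed anhydride 15). The cut is made here because C4a is an ortho carbon of a symmetric 3,5-dialkoxyphenoxy ring: acylation has no regiochemical choice, both pyranones form in one operation, and the ring A fragments become the purchasable phenols 8 and 12. The forward reaction has to acylate ring A and not ring B, which the Z geometry of each arm secures.

Diacid 14 comes from diester 13 by ester hydrolysis. Diester 13 is cut at O1–C2 of unit 2, giving alkynoate 11 and 3,5-bis(benzyloxy)phenol 12; the forward reaction is an anti conjugate addition of the phenol to the triple bond, which sets the Z enol ether.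

Alkynoate 11 is cut at the bond between C1' of ring B2 and C2 of unit 2, giving aryl iodide 9 and methyl propiolate 10. An sp2–sp coupling brings in C2, C3 and C4 of unit 2 in one piece.

Aryl iodide 9 is cut at O1–C2 of unit 1, giving arylpropiolate 7 and 3,5-dimethoxyphenol 8. Placing this addition before the second alkynoate exists means the two phenols cannot be confused.

Arylpropiolate 7 is cut at C3–C4 (carboxylation of lithium acetylide 6, made from terminal alkyne 5) and then at C2–C3 (one-carbon homologation of aldehyde 4). Both forward steps use only non-nucleophilic or carbonate bases, so the C–I bond is not touched.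

Aldehyde 4 is cut at the diaryl ether bond on C4' of ring B1, giving fluoroaldehyde 2 and 4-iodo-2-methoxyphenol 3. The para formyl group activates fluoride displacement. The phenol of 4-fluoro-3-hydroxybenzaldehyde 1 has to be benzylated first (to 2), because a phenoxide would shut down the substitution; the same benzyl group then serves as the 3'-O protecting group to the end.

## Alternatives that were turned down

Alternative 1: Ring B1 is disconnected at C1'–C2' and C5'–C6' and grown last by a [4+2] cycloaddition. The 1-amino-2-aryloxy-3-siloxydiene A2, which carries complete unit 2 on its aryloxy group, would add to the 2-(2-nitrovinyl)chromone A3 of unit 1; double elimination of the amino and nitro groups would aromatise the new ring to give A1.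
- For it: the route is fully convergent, the bridging oxygen arrives on the diene so no hindered diaryl ether has to be made, both 3-oxygens are in place beforehand, and the 3'-oxygen of ring B1 emerges as a silyl ether orthogonal to all benzyl ethers. On convergence and on avoiding a late oxidation it is stronger than the chosen route.
- Against it: each half needs its own flavonol synthesis and then several more steps to become A2 or A3. Diene A2 is a hydrolytically labile, fully substituted aminosiloxydiene whose formation requires regioselective enol silylation of an α-aryloxy enaminone. In A3 the chromone C2=C3 bond is itself an acceptor and the vinylchromone can act as a diene. The aromatisation must proceed without loss of the silyl group.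
- Comparison: the chosen strategy makes both heterocycles by one reaction type from two purchasable phenols and carries a single chain of intermediates. It pays for this with a linear sequence and a late twofold C3 oxygenation.

Alternative 2: Ring C1 is disconnected at C3–C4 and O1–C2. The lithium enolate of the benzyloxymethyl ketone A6 (ring B1, already bearing benzylated unit 2) would attack the carbonyl of the benzodioxinone A5 (5-benzyloxy, 7-methoxy); collapse of the ketal and acid cyclodehydration would give A4.
- For it: the 3-oxygen of unit 1 is installed directly, ring A1 is differentiated from the start so no chelation-controlled demethylation is needed, and the endgame is a single hydrogenolysis. On these three points it is stronger than the chosen route.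
- Against it: it solves one unit only, since A6 presupposes a finished unit 2 made by some other ring C construction. The carbonyl of A5 is deactivated by ortho and para oxygens and shielded by the 5-benzyloxy group. The α-alkoxy ketone enolate must be used in excess because the diketone product is more acidic, and it must not attack C2 of the chromone already present in A6. A5 itself needs a regioselective differentiation of a trihydroxybenzoate.
- Comparison: the chosen strategy treats both units alike in one step and needs no differentiated ring A building block. It gives up the direct 3-oxygenation and the simple hydrogenolytic finish.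

Alternative 3: Ring C2 is disconnected at C4a–C4, C4–C3 and O1–C2. A palladium-catalysed carbonylative three-component annulation of the iodophenol A8 with the ring B2 alkyne A9 (carrying benzylated unit 1) and an amine base would give A7.
- For it: three bonds form in one step, the route is convergent, and unit 1 arrives complete. Per step this is as strong as one of the two closures of the chosen route.
- Against it: the iodide of A8 is flanked by two ortho oxygens on a very electron-rich ring, so carbonyl insertion competes with direct alkynylation (leading to benzofurans), and the ynone intermediate can close 5-exo to an aurone. A8 needs a regioselective mono-iodination. Ring C2 still lacks its 3-oxygen, so C3 oxidation must be run on a molecule that already contains a finished flavonol. Unit 1 needs a separate synthesis.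
- Comparison: the chosen strategy closes both rings in one operation, oxidises both C3 positions together, and needs no pressurised gas or ring A halide.

Key step: step 9

## Route

Step 1
Reactants: 1 4-fluoro-3-hydroxybenzaldehyde
Product: 2 3-(benzyloxy)-4-fluorobenzaldehyde
Conditions: BnBr, K2CO3, DMF, rt
Reagents that add atoms: benzyl bromide, BrCc1ccccc1
Why: Williamson O-alkylation of the phenol; it removes the phenoxide that would deactivate the ring in the next step and installs the final protecting group of the 3'-oxygen of ring B1.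

Step 2
Reactants: 2 3-(benzyloxy)-4-fluorobenzaldehyde; 3 4-iodo-2-methoxyphenol
Product: 4 3-(benzyloxy)-4-(4-iodo-2-methoxyphenoxy)benzaldehyde
Conditions: K2CO3, DMSO, 100 °C
Reagents that add atoms: none
Why: Nucleophilic aromatic substitution (SNAr); the para formyl group stabilises the Meisenheimer adduct and fluoride leaves, while the aryl iodide is inert without a transition metal.

Step 3
Reactants: 4 3-(benzyloxy)-4-(4-iodo-2-methoxyphenoxy)benzaldehyde
Product: 5 2-(benzyloxy)-4-ethynyl-1-(4-iodo-2-methoxyphenoxy)benzene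
Conditions: dimethyl (1-diazo-2-oxopropyl)phosphonate, K2CO3, MeOH/THF, 0 °C to rt
Reagents that add atoms: dimethyl (1-diazo-2-oxopropyl)phosphonate, CC(=O)C(=[N+]=[N-])P(=O)(OC)OC
Why: Seyferth–Gilbert homologation in the Ohira–Bestmann form; the aldehyde has no α-hydrogen, and because no organolithium is used the C–I bond is not exchanged.

Step 4
Reactants: 5 2-(benzyloxy)-4-ethynyl-1-(4-iodo-2-methoxyphenoxy)benzene
Product: 7 methyl 3-[3-(benzyloxy)-4-(4-iodo-2-methoxyphenoxy)phenyl]prop-2-ynoate, via lithium acetylide 6 (not isolated)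
Conditions: LiN(SiMe3)2, THF, −78 °C; ClCO2Me, −78 to 0 °C
Reagents that add atoms: methyl chloroformate, COC(=O)Cl
Why: Deprotonation of the terminal alkyne by an amide base, which does not undergo iodine–lithium exchange, followed by C-acylation of the acetylide with the chloroformate.

Step 5
Reactants: 7 methyl 3-[3-(benzyloxy)-4-(4-iodo-2-methoxyphenoxy)phenyl]prop-2-ynoate; 8 3,5-dimethoxyphenol
Product: 9 methyl (Z)-3-[3-(benzyloxy)-4-(4-iodo-2-methoxyphenoxy)phenyl]-3-(3,5-dimethoxyphenoxy)prop-2-enoate
Conditions: Cs2CO3 (cat.), DMF, 50–60 °C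
Reagents that add atoms: none
Why: Base-catalysed oxa-Michael addition of the phenoxide to the arylpropiolate; anti protonation of the vinyl anion places the aryloxy group cis to the ester (Z), and the caesium phenoxide in DMF should react at oxygen, not at ring carbon.

Step 6
Reactants: 9 methyl (Z)-3-[3-(benzyloxy)-4-(4-iodo-2-methoxyphenoxy)phenyl]-3-(3,5-dimethoxyphenoxy)prop-2-enoate; 10 methyl propiolate
Product: 11 methyl (Z)-3-[3-(benzyloxy)-4-[2-methoxy-4-(3-methoxy-3-oxoprop-1-yn-1-yl)phenoxy]phenyl]-3-(3,5-dimethoxyphenoxy)prop-2-enoate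
Conditions: PdCl2(PPh3)2 (cat.), CuI (cat.), K2CO3, THF, 50 °C, degassed, slow addition of 10 in excess
Reagents that add atoms: none
Why: Sonogashira coupling; the aryl iodide adds oxidatively to zerovalent palladium at mild temperature, the inorganic base avoids amine conjugate addition to the propiolate, and the enol ether ester is a spectator.

Step 7
Reactants: 11 methyl (Z)-3-[3-(benzyloxy)-4-[2-methoxy-4-(3-methoxy-3-oxoprop-1-yn-1-yl)phenoxy]phenyl]-3-(3,5-dimethoxyphenoxy)prop-2-enoate; 12 3,5-bis(benzyloxy)phenol
Product: 13 methyl (Z)-3-[3,5-bis(benzyloxy)phenoxy]-3-[4-[2-(benzyloxy)-4-[(Z)-1-(3,5-dimethoxyphenoxy)-3-methoxy-3-oxoprop-1-en-1-yl]phenoxy]-3-methoxyphenyl]prop-2-enoate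
Conditions: Cs2CO3 (cat.), 12 (1.05 equiv), DMF, rt to 50 °C
Reagents that add atoms: none
Why: Second oxa-Michael addition; the alkynoate is a far better acceptor than the β,β-disubstituted enol ether ester already present, so a near-stoichiometric amount of phenol should add only to the triple bond, again anti to give the Z isomer.

Step 8
Reactants: 13 the (Z,Z)-dimethyl diester
Product: 14 (Z)-3-[3,5-bis(benzyloxy)phenoxy]-3-[4-[2-(benzyloxy)-4-[(Z)-2-carboxy-1-(3,5-dimethoxyphenoxy)ethenyl]phenoxy]-3-methoxyphenyl]prop-2-enoic acid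
Conditions: LiOH·H2O, THF/H2O, rt; then 1 M HCl to pH 3, 0 °C
Reagents that add atoms: lithium hydroxide (its oxygen ends up in the two carboxyl groups), [Li+].[OH-]
Why: Saponification by acyl–oxygen cleavage; without alcohol co-solvent no alkoxide is present to exchange the aryloxy groups, and cold mild acidification spares the enol ethers.

Step 9
Reactants: 14 the (Z,Z)-diacid
Product: 16 2-[3-(benzyloxy)-4-[4-[5,7-bis(benzyloxy)-4-oxo-4H-chromen-2-yl]-2-methoxyphenoxy]phenyl]-5,7-dimethoxy-4H-chromen-4-one, via bis(trifluoroacetic mixed anhydride) 15 (not isolated)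
Conditions: (CF3CO)2O (3 equiv), CH2Cl2 (0.02 M), 0 °C to rt
Reagents that add atoms: none
Why: Each carboxyl group is converted into its mixed trifluoroacetic anhydride, which ionises with help from the β-aryloxy oxygen to an acylium-type electrophile. The ring carbon ortho to the ether oxygen of each 3,5-dialkoxyphenoxy group, activated ortho and para by the two alkoxy groups, attacks the acyl carbon and proton loss restores the arene (intramolecular Friedel–Crafts acylation). The closest known reaction type is the acid- or anhydride-mediated cyclisation of (Z)-3-aryloxycinnamic acids to flavones and of 2-aryloxybenzoic acids to xanthones. Ring C1 and ring C2 each close in a six-membered mode, exo at the acyl carbon, forming C4–C4a of unit 1 and of unit 2. No stereocentre is formed. The step needs attack on ring A and not on ring B, which the Z geometry secures by holding each acyl group beside its aryloxy ring; it needs no regiocontrol on ring A because the two ortho carbons of each symmetric ring are equivalent. It also needs ring closure to outrun intermolecular acylation and C-trifluoroacetylation, which high dilution, low temperature and the six-membered transition state favour, and once closed each ring A is deactivated by its C4 carbonyl. Only trifluoroacetic acid in dilute CH2Cl2 is liberated, which the benzyl ethers and the diaryl ether should tolerate.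

Step 10
Reactants: 16 the bis-flavone
Product: 18 2-[3-(benzyloxy)-4-[4-[5,7-bis(benzyloxy)-3-hydroxy-4-oxo-4H-chromen-2-yl]-2-methoxyphenoxy]phenyl]-3-hydroxy-5,7-dimethoxy-4H-chromen-4-one, via bis(2,3-epoxide) 17 (not isolated)
Conditions: dimethyldioxirane (acetone solution, excess), CH2Cl2, 0 °C to rt, dark; evaporate; p-TsOH·H2O (cat.), CH2Cl2, rt
Reagents that add atoms: dimethyldioxirane, CC1(C)OO1
Why: Electrophilic epoxidation of the C2=C3 enol ether bond of each fully O-alkylated chromone, then acid opening of each oxirane at C2 to the oxocarbenium ion and loss of H3 to give the 3-hydroxychromone; this is the known flavone-to-flavonol conversion run twice in one molecule.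

Step 11
Reactants: 18 the protected bis-flavonol
Product: 19 2-[4-[4-(3,5-dihydroxy-7-methoxy-4-oxo-4H-chromen-2-yl)-2-hydroxyphenoxy]-3-methoxyphenyl]-3,5,7-trihydroxy-4H-chromen-4-one (CNP0190193.0)
Conditions: BCl3 (excess), C6HMe5, CH2Cl2, −78 to 0 °C; MeOH, then H2O, under argon
Reagents that add atoms: none
Why: Lewis-acid dealkylation; BCl3 cleaves the three aryl benzyl ethers (benzyl cations trapped by pentamethylbenzene) and, through chelation with the C4 carbonyl, the peri 5-methyl ether of unit 1, while the unchelated 7-methyl and 3'-methyl ethers and the diaryl ether should remain.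

## Compound list

1 | 4-fluoro-3-hydroxybenzaldehyde | O=Cc1ccc(F)c(O)c1 | starting material
2 | 3-(benzyloxy)-4-fluorobenzaldehyde | O=Cc1ccc(F)c(OCc2ccccc2)c1 | intermediate
3 | 4-iodo-2-methoxyphenol | COc1cc(I)ccc1O | starting material
4 | 3-(benzyloxy)-4-(4-iodo-2-methoxyphenoxy)benzaldehyde | O=Cc1ccc(Oc2ccc(I)cc2OC)c(OCc2ccccc2)c1 | intermediate
5 | 2-(benzyloxy)-4-ethynyl-1-(4-iodo-2-methoxyphenoxy)benzene | C#Cc1ccc(Oc2ccc(I)cc2OC)c(OCc2ccccc2)c1 | intermediate
6 | lithium acetylide of 5 | [Li]C#Cc1ccc(Oc2ccc(I)cc2OC)c(OCc2ccccc2)c1 | intermediate (not isolated)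
7 | methyl 3-[3-(benzyloxy)-4-(4-iodo-2-methoxyphenoxy)phenyl]prop-2-ynoate | COC(=O)C#Cc1ccc(Oc2ccc(I)cc2OC)c(OCc2ccccc2)c1 | intermediate
8 | 3,5-dimethoxyphenol | COc1cc(O)cc(OC)c1 | starting material
9 | methyl (Z)-3-[3-(benzyloxy)-4-(4-iodo-2-methoxyphenoxy)phenyl]-3-(3,5-dimethoxyphenoxy)prop-2-enoate | COC(=O)/C=C(\Oc1cc(OC)cc(OC)c1)c1ccc(Oc2ccc(I)cc2OC)c(OCc2ccccc2)c1 | intermediate
10 | methyl propiolate | C#CC(=O)OC | starting material
11 | methyl (Z)-3-[3-(benzyloxy)-4-[2-methoxy-4-(3-methoxy-3-oxoprop-1-yn-1-yl)phenoxy]phenyl]-3-(3,5-dimethoxyphenoxy)prop-2-enoate | COC(=O)/C=C(\Oc1cc(OC)cc(OC)c1)c1ccc(Oc2ccc(C#CC(=O)OC)cc2OC)c(OCc2ccccc2)c1 | intermediate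
12 | 3,5-bis(benzyloxy)phenol | Oc1cc(OCc2ccccc2)cc(OCc2ccccc2)c1 | starting material
13 | methyl (Z)-3-[3,5-bis(benzyloxy)phenoxy]-3-[4-[2-(benzyloxy)-4-[(Z)-1-(3,5-dimethoxyphenoxy)-3-methoxy-3-oxoprop-1-en-1-yl]phenoxy]-3-methoxyphenyl]prop-2-enoate | COC(=O)/C=C(\Oc1cc(OC)cc(OC)c1)c1ccc(Oc2ccc(cc2OC)/C(Oc2cc(OCc3ccccc3)cc(OCc3ccccc3)c2)=C/C(=O)OC)c(OCc2ccccc2)c1 | intermediate
14 | (Z)-3-[3,5-bis(benzyloxy)phenoxy]-3-[4-[2-(benzyloxy)-4-[(Z)-2-carboxy-1-(3,5-dimethoxyphenoxy)ethenyl]phenoxy]-3-methoxyphenyl]prop-2-enoic acid | OC(=O)/C=C(\Oc1cc(OC)cc(OC)c1)c1ccc(Oc2ccc(cc2OC)/C(Oc2cc(OCc3ccccc3)cc(OCc3ccccc3)c2)=C/C(O)=O)c(OCc2ccccc2)c1 | intermediate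
15 | bis(mixed anhydride) of 14 with trifluoroacetic acid, both alkenes Z | FC(F)(F)C(=O)OC(=O)/C=C(\Oc1cc(OC)cc(OC)c1)c1ccc(Oc2ccc(cc2OC)/C(Oc2cc(OCc3ccccc3)cc(OCc3ccccc3)c2)=C/C(=O)OC(=O)C(F)(F)F)c(OCc2ccccc2)c1 | intermediate (not isolated)
16 | 2-[3-(benzyloxy)-4-[4-[5,7-bis(benzyloxy)-4-oxo-4H-chromen-2-yl]-2-methoxyphenoxy]phenyl]-5,7-dimethoxy-4H-chromen-4-one | COc1cc(OC)c2c(=O)cc(-c3ccc(Oc4ccc(-c5cc(=O)c6c(OCc7ccccc7)cc(OCc7ccccc7)cc6o5)cc4OC)c(OCc7ccccc7)c3)oc2c1 | intermediate
17 | bis(2,3-epoxide) of 16 (oxirane across C2–C3 of each unit; mixture of diastereomers, each racemic, configuration not defined) | COc1cc(OC)c2C(=O)C3OC3(c3ccc(Oc4ccc(C56OC5C(=O)c5c(OCc7ccccc7)cc(OCc7ccccc7)cc5O6)cc4OC)c(OCc4ccccc4)c3)Oc2c1 | intermediate (not isolated)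
18 | 2-[3-(benzyloxy)-4-[4-[5,7-bis(benzyloxy)-3-hydroxy-4-oxo-4H-chromen-2-yl]-2-methoxyphenoxy]phenyl]-3-hydroxy-5,7-dimethoxy-4H-chromen-4-one | COc1cc(OC)c2c(=O)c(O)c(-c3ccc(Oc4ccc(-c5oc6cc(OCc7ccccc7)cc(OCc7ccccc7)c6c(=O)c5O)cc4OC)c(OCc7ccccc7)c3)oc2c1 | intermediate
19 | 2-[4-[4-(3,5-dihydroxy-7-methoxy-4-oxo-4H-chromen-2-yl)-2-hydroxyphenoxy]-3-methoxyphenyl]-3,5,7-trihydroxy-4H-chromen-4-one | COc1cc(O)c2c(=O)c(O)c(-c3ccc(Oc4ccc(-c5oc6cc(O)cc(O)c6c(=O)c5O)cc4OC)c(O)c3)oc2c1 | target

## Step count and least certain steps

Total: 11 steps. Longest linear sequence: 11 steps (1 to 19); the route is linear, with 3, 8, 10 and 12 added as purchased building blocks.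

Step 9 (key step). The most likely failure is slow ionisation of the vinylogous mixed anhydride, which would let intermolecular acylation or C-trifluoroacetylation of the still uncyclised, very electron-rich phenoxy rings compete. Two further risks are acid-induced E/Z equilibration followed by acylation of ring B1 para to its benzyloxy group (indenone formation), and partial loss or migration of benzyl groups if a stronger acid has to be added. Fallback: starting from 14, both acids are converted under neutral conditions with 1-chloro-N,N,2-trimethylprop-1-en-1-amine in CH2Cl2 into the bis(acyl chloride) F1. This is ionised with AgOSO2CF3 in the presence of 2,6-di-tert-butyl-4-methylpyridine at low temperature, so that ring closure proceeds without any external acylating agent or free protic acid, and the route is rejoined at 16. The one-ring-at-a-time sequence described under step 7 serves the same purpose.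

Step 7. Two processes threaten it: exchange of the 3,5-dimethoxyphenoxy group of the first enol ether by the incoming phenoxide (addition–elimination at the vinylogous carbonate), which would scramble the two ring A patterns, and attack of the phloroglucinol-type phenoxide through carbon, which would end in a 4-arylcoumarin. Fallback: starting from 9, unit 1 is locked before the second phenol is introduced. Saponification gives the acid F2, which with trifluoroacetic anhydride forms the mixed anhydride F3 (not isolated) and closes to the iodoflavone F4. Sonogashira coupling of F4 with 10 gives the alkynoate F5, oxa-Michael addition of 12 gives the enol ether ester F6, saponification gives the acid F7, and a second anhydride closure through the mixed anhydride F8 (not isolated) rejoins the route at 16.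

Step 6. Base-induced oligomerisation and conjugate addition of methyl propiolate, and oxidative homocoupling of the alkyne, can consume the coupling partner faster than the electron-rich aryl iodide reacts. Fallback: starting from 9, Sonogashira coupling with ethynyltrimethylsilane (PdCl2(PPh3)2, CuI, Et3N) gives the silylalkyne F9. Desilylation with Bu4NF buffered by acetic acid gives the terminal alkyne F10. Deprotonation with LiN(SiMe3)2 at −78 °C gives the lithium acetylide F11, and methyl chloroformate returns the route to 11.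

Step 10. The twofold epoxidation is slow, so excess dioxirane may oxidise benzylic C–H bonds of the benzyl ethers or the alkoxy-substituted B rings, or the second epoxidation may stall. Fallback: starting from 16, twofold C3 deprotonation with LiN(i-Pr)2 in THF at −78 °C gives the dilithio compound F12. Trapping with B(OMe)3 gives the bis(dimethyl boronate) F13, and oxidation with H2O2 in acetic acid rejoins the route at 18.

Step 11. Boron may be sequestered in the 3-O/4-O chelates so that the 5-methyl ether of unit 1 is cleaved incompletely, forcing longer or warmer treatment that starts to demethylate the 3'-methoxy group. Benzyl cations may also alkylate the phloroglucinol ring if trapping is inefficient. Fallback: starting from 18, the benzyl ethers are first removed by hydrogenolysis (H2, Pd/C (palladium on carbon), THF/MeOH) to give the 5-O-methyl compound F14. A separate chelation-controlled demethylation with AlCl3 in acetonitrile then gives 19.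

## Further compounds

F1 | step 9 | bis(acyl chloride) of 14, both alkenes Z | ClC(=O)/C=C(\Oc1cc(OC)cc(OC)c1)c1ccc(Oc2ccc(cc2OC)/C(Oc2cc(OCc3ccccc3)cc(OCc3ccccc3)c2)=C/C(Cl)=O)c(OCc2ccccc2)c1
F2 | step 7 | (Z)-3-[3-(benzyloxy)-4-(4-iodo-2-methoxyphenoxy)phenyl]-3-(3,5-dimethoxyphenoxy)prop-2-enoic acid | OC(=O)/C=C(\Oc1cc(OC)cc(OC)c1)c1ccc(Oc2ccc(I)cc2OC)c(OCc2ccccc2)c1
F3 | step 7 | mixed anhydride of F2 with trifluoroacetic acid | FC(F)(F)C(=O)OC(=O)/C=C(\Oc1cc(OC)cc(OC)c1)c1ccc(Oc2ccc(I)cc2OC)c(OCc2ccccc2)c1
F4 | step 7 | 2-[3-(benzyloxy)-4-(4-iodo-2-methoxyphenoxy)phenyl]-5,7-dimethoxy-4H-chromen-4-one | COc1cc(OC)c2c(=O)cc(-c3ccc(Oc4ccc(I)cc4OC)c(OCc4ccccc4)c3)oc2c1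
F5 | step 7 | methyl 3-[4-[2-(benzyloxy)-4-(5,7-dimethoxy-4-oxo-4H-chromen-2-yl)phenoxy]-3-methoxyphenyl]prop-2-ynoate | COC(=O)C#Cc1ccc(Oc2ccc(cc2OCc2ccccc2)-c2cc(=O)c3c(OC)cc(OC)cc3o2)c(OC)c1
F6 | step 7 | methyl (Z)-3-[3,5-bis(benzyloxy)phenoxy]-3-[4-[2-(benzyloxy)-4-(5,7-dimethoxy-4-oxo-4H-chromen-2-yl)phenoxy]-3-methoxyphenyl]prop-2-enoate | COC(=O)/C=C(\Oc1cc(OCc2ccccc2)cc(OCc2ccccc2)c1)c1ccc(Oc2ccc(cc2OCc2ccccc2)-c2cc(=O)c3c(OC)cc(OC)cc3o2)c(OC)c1
F7 | step 7 | (Z)-3-[3,5-bis(benzyloxy)phenoxy]-3-[4-[2-(benzyloxy)-4-(5,7-dimethoxy-4-oxo-4H-chromen-2-yl)phenoxy]-3-methoxyphenyl]prop-2-enoic acid | OC(=O)/C=C(\Oc1cc(OCc2ccccc2)cc(OCc2ccccc2)c1)c1ccc(Oc2ccc(cc2OCc2ccccc2)-c2cc(=O)c3c(OC)cc(OC)cc3o2)c(OC)c1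
F8 | step 7 | mixed anhydride of F7 with trifluoroacetic acid | FC(F)(F)C(=O)OC(=O)/C=C(\Oc1cc(OCc2ccccc2)cc(OCc2ccccc2)c1)c1ccc(Oc2ccc(cc2OCc2ccccc2)-c2cc(=O)c3c(OC)cc(OC)cc3o2)c(OC)c1
F9 | step 6 | methyl (Z)-3-[3-(benzyloxy)-4-[2-methoxy-4-[2-(trimethylsilyl)ethynyl]phenoxy]phenyl]-3-(3,5-dimethoxyphenoxy)prop-2-enoate | COC(=O)/C=C(\Oc1cc(OC)cc(OC)c1)c1ccc(Oc2ccc(C#C[Si](C)(C)C)cc2OC)c(OCc2ccccc2)c1
F10 | step 6 | methyl (Z)-3-[3-(benzyloxy)-4-(4-ethynyl-2-methoxyphenoxy)phenyl]-3-(3,5-dimethoxyphenoxy)prop-2-enoate | COC(=O)/C=C(\Oc1cc(OC)cc(OC)c1)c1ccc(Oc2ccc(C#C)cc2OC)c(OCc2ccccc2)c1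
F11 | step 6 | lithium acetylide of F10 | COC(=O)/C=C(\Oc1cc(OC)cc(OC)c1)c1ccc(Oc2ccc(C#C[Li])cc2OC)c(OCc2ccccc2)c1
F12 | step 10 | 3,3-dilithio derivative of 16 (lithium at C3 of each chromone) | COc1cc(OC)c2c(=O)c([Li])c(-c3ccc(Oc4ccc(-c5oc6cc(OCc7ccccc7)cc(OCc7ccccc7)c6c(=O)c5[Li])cc4OC)c(OCc7ccccc7)c3)oc2c1
F13 | step 10 | bis(dimethyl boronate) of 16 (dimethoxyboryl group at C3 of each chromone) | COc1cc(OC)c2c(=O)c(B(OC)OC)c(-c3ccc(Oc4ccc(-c5oc6cc(OCc7ccccc7)cc(OCc7ccccc7)c6c(=O)c5B(OC)OC)cc4OC)c(OCc7ccccc7)c3)oc2c1
F14 | step 11 | 2-[4-[4-(3-hydroxy-5,7-dimethoxy-4-oxo-4H-chromen-2-yl)-2-hydroxyphenoxy]-3-methoxyphenyl]-3,5,7-trihydroxy-4H-chromen-4-one | COc1cc(OC)c2c(=O)c(O)c(-c3ccc(Oc4ccc(-c5oc6cc(O)cc(O)c6c(=O)c5O)cc4OC)c(O)c3)oc2c1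
A1 | alternative 1 | pentabenzyl ether of the target with a tert-butyldimethylsilyl group on the 3'-oxygen of ring B1 | COc1cc(OCc7ccccc7)c2c(=O)c(OCc7ccccc7)c(-c3ccc(Oc4ccc(-c5oc6cc(OCc7ccccc7)cc(OCc7ccccc7)c6c(=O)c5OCc7ccccc7)cc4OC)c(O[Si](C)(C)C(C)(C)C)c3)oc2c1
A2 | alternative 1 | 1-(dimethylamino)-2-aryloxy-3-(tert-butyldimethylsilyloxy)buta-1,3-diene whose aryloxy group is ring B2 carrying tribenzylated unit 2 | CN(C)/C=C(\Oc1ccc(cc1OC)-c1oc2cc(OCc3ccccc3)cc(OCc3ccccc3)c2c(=O)c1OCc1ccccc1)C(=C)O[Si](C)(C)C(C)(C)C
A3 | alternative 1 | 3,5-bis(benzyloxy)-7-methoxy-2-[(E)-2-nitroethenyl]-4H-chromen-4-one | COc1cc(OCc2ccccc2)c2c(=O)c(OCc3ccccc3)c(/C=C/[N+](=O)[O-])oc2c1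
A4 | alternative 2 | hexabenzyl ether of the target | COc1cc(OCc7ccccc7)c2c(=O)c(OCc7ccccc7)c(-c3ccc(Oc4ccc(-c5oc6cc(OCc7ccccc7)cc(OCc7ccccc7)c6c(=O)c5OCc7ccccc7)cc4OC)c(OCc7ccccc7)c3)oc2c1
A5 | alternative 2 | 5-(benzyloxy)-7-methoxy-2,2-dimethyl-4H-1,3-benzodioxin-4-one | COc1cc(OCc2ccccc2)c2C(=O)OC(C)(C)Oc2c1
A6 | alternative 2 | 2-(benzyloxy)-1-[3-(benzyloxy)-4-[4-[3,5,7-tris(benzyloxy)-4-oxo-4H-chromen-2-yl]-2-methoxyphenoxy]phenyl]ethan-1-one | O=C(COCc1ccccc1)c1ccc(Oc2ccc(cc2OC)-c2oc3cc(OCc4ccccc4)cc(OCc4ccccc4)c3c(=O)c2OCc2ccccc2)c(OCc2ccccc2)c1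
A7 | alternative 3 | pentabenzyl compound with unit 1 complete and unit 2 as the flavone lacking its 3-oxygen | COc1cc(OCc7ccccc7)c2c(=O)c(OCc7ccccc7)c(-c3ccc(Oc4ccc(-c5cc(=O)c6c(OCc7ccccc7)cc(OCc7ccccc7)cc6o5)cc4OC)c(OCc7ccccc7)c3)oc2c1
A8 | alternative 3 | 3,5-bis(benzyloxy)-2-iodophenol | Oc1cc(OCc2ccccc2)cc(OCc2ccccc2)c1I
A9 | alternative 3 | 3,5-bis(benzyloxy)-2-[3-(benzyloxy)-4-(4-ethynyl-2-methoxyphenoxy)phenyl]-7-methoxy-4H-chromen-4-one | C#Cc1ccc(Oc2ccc(cc2OCc2ccccc2)-c2oc3cc(OC)cc(OCc4ccccc4)c3c(=O)c2OCc2ccccc2)c(OC)c1
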